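## Analysis of the target

The target is a cyclohex-3-ene carrying five oxygens. The ring is numbered C1 (quaternary carbinol bearing the exocyclic C7H2OBz arm), C2 (CH–OBz), C3=C4, C5 and C6 (both CH–OH). In this numbering the four stereocentres are (1S,2S,5R,6S). The C1 hydroxyl is cis to the C6 hydroxyl, the C5 and C6 hydroxyls are trans, and the C2 benzoate is trans to the C1 hydroxyl, so it is cis to the C7 arm and cis to the C5 hydroxyl across the alkene. The sensitive points are the two benzoates, which can migrate to three free neighbouring hydroxyls under base, and the allylic C–O bonds at C2 and C5, which can ionise or transpose in strong acid. The synthesis is hard because C1 is fully substituted and flanked by stereocentres on both sides, and because exactly two of five oxygens (C7 and C2) must be acylated. The strategy rests on three observations: C7–C1–C6 is a dihydroxyacetone unit with C1 at the ketone oxidation level, the C5/C6 diol has the D-threo configuration that fructose-1,6-bisphosphate aldolase produces, and C2 can be brought in as a nitro-bearing nucleophilic carbon that later becomes the carbinol. Both C–C bonds to the three-carbon ketone unit (C5–C6 and C1–C2) can therefore be made in water without protecting groups.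

## Retrosynthetic reasoning

**19 back to 17 (C–O disconnections).** The last operations are kept to the release of the C5/C6 diol (18 to 19) and the esterification of C2 with 9 (17 to 18). In 17 the C5/C6 oxygens are tied up in a bis-ketal, C7 is already a benzoate and C1–OH is tertiary, so the C2 hydroxyl is the only acylable position. The forward steps must avoid acyl migration and ionisation of the allylic positions.

**17 back to 16 (C2–H bond).** The C2 carbinol is cut to the C2 ketone of enone 16. The required C2–O bond is trans to the C1 hydroxyl, which is the outcome of hydride delivery from a boron bound to O1. The neighbouring quaternary stereocentre thus controls C2, and the forward reduction needs no external chiral reagent. It must override the intrinsic axial-attack preference, which would give the other epimer.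

**16 back to 13 (C3=C4 alkene).** The alkene is removed to the saturated ketone 13 by way of its silyl enol ether 14 and the silylated enone 15. C1 has no hydrogen, so the ketone can only enolise towards C3, and dehydrogenation can only place the alkene at C3=C4. The forward step must introduce the unsaturation without base, since the enone has an acidic C5–H next to a C6 leaving group.

**13 back to 10 (C2=O from C2–NO2).** The ketone is traced to the secondary nitro compound 11, and 11 to the free tertiary alcohol 10. The nitro group is what makes C2 nucleophilic in the ring-forming step, and it is a latent carbonyl. O1 is silylated before the nitronate is formed so that the ring cannot reopen by retro-nitroaldol.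

**10 back to 6 (protecting groups).** The C7 benzoate of 10 is already a target feature and comes from 8 and 9. The bis-ketal of 8 is placed on the only trans-diequatorial diol of tetraol 7. 7 is the dephosphorylated form of 6. No group is introduced that is not either in the target or removed in the last step, apart from the temporary silyl ether on O1.

**6 back to 3 and 4 (key disconnection, C1–C2 and C5–C6).** Cutting C1–C2 as a nitroaldol opens the ring to the linear ketose phosphate 5. Cutting C5–C6 as an aldol gives aldehyde 3 and ketone donor 4. These are the two bonds to the three-carbon ketone unit, and the aldolase sets the C5/C6 configuration absolutely. The forward reaction has to join the fragments and then close the ring with C1 set by equilibration.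

**3 back to 1 and 2 (C2–C3 bond).** The aldehyde is the conjugate adduct of 1 to 2. Both are bulk chemicals, and the nitro group and the aldehyde come in at the right oxidation levels.

## Alternatives that were turned down

**Alternative 1:** The carbocycle is opened at C1–C2 and C7–O to a tartrate-derived chain, the (Z)-enal oxime A1, which carries the C5/C6 diol as an acetonide and C1=C7 as a silyl enol ether. In the forward key step NaOCl turns the oxime into a nitrile oxide at C2, which adds across C1=C7 to give the fused isoxazoline A2.
- For: the C3=C4 alkene is present from the start, C5/C6 come from the chiral pool, and one step makes the ring, the quaternary centre, the C7–O bond and C2 at the carbonyl level.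
- Against:
  - The configuration at C1 depends on substrate-controlled facial selectivity through a strained trans-fused acetonide.
  - The tether forces the nitrile oxide carbon onto the oxygen-bearing alkene carbon, against the electronic preference of enol ethers, so dimerisation of the dipole can compete.
  - The silyl enol ether must survive aqueous hypochlorite, and the Z-geometry of A1 must hold.
  - A1 needs desymmetrisation of the tartrate and two different chain extensions, an estimated eight to ten steps.
  - After N–O cleavage of A2 the C2 ketone still has to be reduced trans to O1, but O1 is silylated, and the free C7 hydroxyl would direct hydride to the wrong face.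
- Comparison: this route is stronger on alkene placement, because no Nef or dehydrogenation sequence is needed. The chosen route offers enzyme-set absolute configuration, thermodynamic rather than kinetic control at C1, and a carbocycle in two steps.

**Alternative 2:** The C5–O and C6–O bonds are traced to an epoxide and then to the achiral Birch-derived dienol A3. In the forward key step Hf(OtBu)4, a chiral bishydroxamic acid and cumene hydroperoxide epoxidise one of the two enantiotopic alkenes syn to the C1 hydroxyl, giving epoxy alcohol A4.
- For: it is the shortest access to a chiral core, it is catalytic, the C7 benzoate is in place, the epoxide oxygen at C6 is already cis to the C1 hydroxyl, and opening at C5 with inversion would give the trans diol.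
- Against:
  - The catalyst must choose between two alkenes and between two faces on a bis-allylic tertiary alcohol, and the C1 stereocentre exists only through that choice.
  - A3 is prone to aromatisation under acid.
  - In A4 the remaining alkene is at C2=C3 and C4 is a methylene. The unsaturation must be moved to C3=C4 and oxygen introduced at C2 with defined configuration.
  - The C2 and C5 hydroxyls, both secondary and allylic, would then have to be told apart for a single benzoylation.
- Comparison: this route is stronger on step count to the first chiral intermediate and on catalytic economy. The chosen route has C2 differentiated from the outset as the nitro carbon and does not need to relocate the alkene.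

**Alternative 3:** The C1–C2 bond is cut by a retro-[3,3] shift that reconnects C4 to a lactone oxygen, giving the mannose-derived lactone A5 with an (E)-2-alkoxyvinyl group. In the forward key step KN(SiMe3)2 and tert-butyldimethylsilyl chloride form the silyl ketene acetal of A5, which undergoes Ireland–Claisen ring contraction to the cyclohexenecarboxylic acid A6.
- For: A6 has all four stereocentres, the alkene in place and every oxygen differentiated (C2 ether, C5 silyl ether, C1/C6 acetonide, C7 as acid). It is the most complete key-step product of the four strategies.
- Against:
  - A5 needs a long carbohydrate sequence, with oxidation-state changes at both ends and installation of the E-enol ether.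
  - The lactone enolate has a β-alkoxy leaving group and can eliminate.
  - The rearrangement must pass through a boat-like transition state for the enol ether geometry to translate into the C2 configuration.
  - Afterwards the acid must be reduced and three kinds of protecting group removed.
- Comparison: this route is stronger in what the key step delivers. The chosen route is far shorter up to the carbocycle and uses no protecting group before the ring exists, at the price of the Nef, dehydrogenation and reduction sequence afterwards.

Key step: step 2

Remark: the phosphate monoesters 4, 5 and 6 are drawn as free acids although they are handled in water as salts (4 is bought as its dilithium salt, 6 is isolated as its barium salt). Ring positions in all names follow the C1–C7 numbering of the analysis.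

## Route

Step 1
Reactants: 1 nitromethane; 2 acrolein
Product: 3 4-nitrobutanal
Conditions: 1 (10 equiv), NaOMe (5 mol%), MeOH, −20 → 0 °C; AcOH quench
Reagents that add atoms: none
Why: Base-catalysed Michael addition of the nitromethane anion to the enal forms the C2–C3 bond; the large excess of 1 and the low temperature suppress double addition and the Henry reaction of the product aldehyde.

Step 2
Reactants: 3 4-nitrobutanal; 4 dihydroxyacetone phosphate
Product: 6 [(1S,2R,5R,6S)-1,5,6-trihydroxy-2-nitrocyclohexyl]methyl dihydrogen phosphate, via linear ketose phosphate 5 (not isolated)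
Conditions: 4 (1 equiv, 0.1 M), 3 (1.5 equiv), rabbit muscle fructose-1,6-bisphosphate aldolase, H2O, pH 7.0, 25 °C, until 5 is consumed; BaCl2, EtOH (precipitation)
Reagents that add atoms: none
Why: The lysine-bound enamine of 4 in the aldolase active site adds to the aldehyde carbon of 3 and forms the C5–C6 bond of 5 with the enzyme's invariable (3S,4R) sense, which is 6S,5R in ring numbering. The chain of 5 has no hydroxyl placed for a furanose or pyranose hemiketal, so the C1 ketone stays free, and at pH 7 a fraction of the primary nitro group is present as nitronate, whose carbon (C2) adds to C1 in an intramolecular Henry reaction. The closest known reaction type is this same tandem: aldolase addition of 4 to nitro aldehydes followed by spontaneous nitroaldol cyclisation to nitrocyclitols. The ring closes in the 6-(enolexo)-exo-trig mode, which is favoured. C5 and C6 are controlled by the enzyme; C1 and C2 are controlled thermodynamically, because the Henry step is reversible and the nitro-bearing carbon epimerises through its nitronate. The chair with the C5 hydroxyl, the C6 hydroxyl, the nitro group and the phosphoryloxymethyl arm all equatorial and only the small C1 hydroxyl axial should be the energy minimum, and it has the C1 hydroxyl cis to the C6 hydroxyl as the target requires. The step needs enzyme acceptance of the aldehyde and complete equilibration at C1; the unhindered aldehyde of 3 serves the first, the reversibility of the Henry reaction together with the fixed equatorial anchors at C5 and C6 serves the second, and the configuration at C2 is irrelevant because it later becomes a carbonyl. Ring closure removes 5 from the aldol equilibrium and pulls the enzymatic step forward.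

Step 3
Reactants: 6 [(1S,2R,5R,6S)-1,5,6-trihydroxy-2-nitrocyclohexyl]methyl dihydrogen phosphate
Product: 7 (1S,2R,5R,6S)-1-(hydroxymethyl)-2-nitrocyclohexane-1,5,6-triol
Conditions: acid phosphatase, H2O, pH 4.8, 37 °C; ion-exchange desalting
Reagents that add atoms: none
Why: Enzymatic hydrolysis of the phosphate monoester at a pH where the nitro group is not ionised, so the ring cannot reopen by retro-nitroaldol and no stereocentre is touched.

Step 4
Reactants: 7 (1S,2R,5R,6S)-1-(hydroxymethyl)-2-nitrocyclohexane-1,5,6-triol
Product: 8 5,6-O-[(2S,3S)-2,3-dimethoxybutane-2,3-diyl] acetal of 7 (trans-fused butane-2,3-diacetal; C7–OH and C1–OH free)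
Conditions: butane-2,3-dione (1.3 equiv), HC(OMe)3 (3 equiv), camphorsulfonic acid (10 mol%), MeOH, reflux
Reagents that add atoms: butane-2,3-dione, CC(=O)C(C)=O; trimethyl orthoformate, COC(OC)OC; methanol, CO (the two methoxy groups)
Why: Thermodynamic bis-ketalisation with a 1,2-diketone; only the C5/C6 pair is a vicinal trans-diequatorial diol that can span a trans-fused chair 1,4-dioxane with both methoxy groups axial, and this anomeric arrangement also fixes both acetal carbons as S. The cis C1/C6 pair and the exocyclic C7/C1 pair would give strained or unstabilised acetals.

Step 5
Reactants: 8 5,6-O-[(2S,3S)-2,3-dimethoxybutane-2,3-diyl] acetal of 7; 9 benzoyl chloride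
Product: 10 C7-O-benzoate of 8
Conditions: 9 (1.1 equiv), pyridine, CH2Cl2, 0 °C
Reagents that add atoms: none
Why: Acylation of the only primary hydroxyl; the tertiary C1 hydroxyl does not react with an acid chloride in pyridine at 0 °C.

Step 6
Reactants: 10 C7-O-benzoate of 8
Product: 11 C1-O-trimethylsilyl ether of 10
Conditions: N-(trimethylsilyl)imidazole (3 equiv), CH2Cl2, 25 °C
Reagents that add atoms: N-(trimethylsilyl)imidazole, C[Si](C)(C)n1ccnc1
Why: Silylation of the hindered tertiary alcohol with a powerful neutral trimethylsilyl donor; capping O1 closes the alkoxide pathway to retro-nitroaldol ring opening in the next step.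

Step 7
Reactants: 11 C1-O-trimethylsilyl ether of 10
Product: 13 C2 ketone (1S,5R,6S) carrying C1–OSiMe3 plus C7–OBz plus the 5,6-diacetal, via potassium nitronate 12 (not isolated)
Conditions: KOtBu (1.05 equiv), THF, −78 °C; then dimethyldioxirane (acetone solution, 1.5 equiv), −78 → 0 °C
Reagents that add atoms: dimethyldioxirane, CC1(C)OO1 (carbonyl oxygen of 13); potassium tert-butoxide, CC(C)(C)[O-].[K+] (potassium of 12 only)
Why: Oxidative Nef reaction; the secondary nitro C–H is the only acidic site, the nitronate C=N bond is oxygenated by the dioxirane and the adduct collapses to ketone and nitrite. The C2 configuration is erased as planned, and C1 cannot epimerise because O1 is silylated.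

Step 8
Reactants: 13 C2 ketone carrying C1–OSiMe3
Product: 14 C2 trimethylsilyl enol ether of 13 (C2=C3)
Conditions: Me3SiOTf (1.5 equiv), Et3N (3 equiv), CH2Cl2, 0 °C; used without chromatography
Reagents that add atoms: trimethylsilyl trifluoromethanesulfonate, C[Si](C)(C)OS(=O)(=O)C(F)(F)F
Why: Soft enolisation and O-silylation; C1 is fully substituted, so the enol ether can only form towards C3, and the excess amine keeps the diacetal from ionising.

Step 9
Reactants: 14 C2 trimethylsilyl enol ether of 13
Product: 16 C3=C4 enone with free C1–OH (1S,5R,6S), via C1-silylated enone 15 (not isolated)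
Conditions: Pd(OAc)2 (1.1 equiv), MeCN, 25 °C; then 1 M aq. HCl, THF, 0 °C
Reagents that add atoms: none
Why: Saegusa–Ito oxidation; silicon-to-palladium exchange gives a C3-bound enolate of divalent palladium, and syn β-hydride elimination from C4 gives the C3=C4 enone and zerovalent palladium. The dilute acid then cleaves the tertiary trimethylsilyl ether without touching the diacetal or the benzoate.

Step 10
Reactants: 16 C3=C4 enone with free C1–OH
Product: 17 (1R,2S,5R,6S) allylic alcohol with the C2–OH trans to the C1–OH
Conditions: Me4NBH(OAc)3 (5 equiv), MeCN/AcOH (1:1), −20 °C
Reagents that add atoms: none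
Why: Evans–Saksena hydroxyl-directed reduction; the C1 hydroxyl exchanges onto boron and the hydride is delivered intramolecularly to the carbonyl face that carries O1, so the new C2 hydroxyl is trans to the C1 hydroxyl and cis to C7 (2S). The triacetoxyborohydride does not reduce ketones intermolecularly, so neither the opposite face nor the conjugate position should be attacked.

Step 11
Reactants: 17 (1R,2S,5R,6S) allylic alcohol; 9 benzoyl chloride
Product: 18 C2-O-benzoate of 17 (C2,C7-dibenzoate diacetal)
Conditions: 9 (1.5 equiv), pyridine, 4-(dimethylamino)pyridine (10 mol%), CH2Cl2, 0 → 25 °C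
Reagents that add atoms: none
Why: Nucleophile-catalysed acylation of the only secondary hydroxyl; the tertiary C1 hydroxyl stays free.

Step 12
Reactants: 18 C2,C7-dibenzoate diacetal
Product: 19 [(1S,2S,5R,6S)-2-(benzoyloxy)-1,5,6-trihydroxycyclohex-3-en-1-yl]methyl benzoate
Conditions: CF3CO2H/H2O (9:1), 25 °C, minutes; evaporation with toluene
Reagents that add atoms: none
Why: Acid hydrolysis of the bis-ketal releases the C5/C6 diol; the benzoates should survive the brief exposure and no stereocentre is involved.

## Compound list

1 | nitromethane | C[N+](=O)[O-] | starting material
2 | acrolein | C=CC=O | starting material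
3 | 4-nitrobutanal | O=CCCC[N+](=O)[O-] | intermediate
4 | dihydroxyacetone phosphate | O=C(CO)COP(=O)(O)O | starting material
5 | (3S,4R)-3,4-dihydroxy-7-nitro-2-oxoheptyl dihydrogen phosphate | O=P(O)(O)OCC(=O)[C@@H](O)[C@H](O)CCC[N+](=O)[O-] | intermediate (not isolated)
6 | [(1S,2R,5R,6S)-1,5,6-trihydroxy-2-nitrocyclohexyl]methyl dihydrogen phosphate | O=P(O)(O)OC[C@@]1(O)[C@H]([N+](=O)[O-])CC[C@@H](O)[C@@H]1O | intermediate
7 | (1S,2R,5R,6S)-1-(hydroxymethyl)-2-nitrocyclohexane-1,5,6-triol | OC[C@@]1(O)[C@H]([N+](=O)[O-])CC[C@@H](O)[C@@H]1O | intermediate
8 | 5,6-O-[(2S,3S)-2,3-dimethoxybutane-2,3-diyl] acetal of 7 | OC[C@@]1(O)[C@H]([N+](=O)[O-])CC[C@H]2O[C@](C)(OC)[C@@](C)(OC)O[C@H]12 | intermediate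
9 | benzoyl chloride | O=C(Cl)c1ccccc1 | starting material
10 | C7-O-benzoate of 8 | O=C(OC[C@@]1(O)[C@H]([N+](=O)[O-])CC[C@H]2O[C@](C)(OC)[C@@](C)(OC)O[C@H]12)c1ccccc1 | intermediate
11 | C1-O-trimethylsilyl ether of 10 | O=C(OC[C@@]1(O[Si](C)(C)C)[C@H]([N+](=O)[O-])CC[C@H]2O[C@](C)(OC)[C@@](C)(OC)O[C@H]12)c1ccccc1 | intermediate
12 | potassium nitronate of 11 | O=C(OC[C@@]1(O[Si](C)(C)C)C(=[N+]([O-])[O-])CC[C@H]2O[C@](C)(OC)[C@@](C)(OC)O[C@H]12)c1ccccc1.[K+] | intermediate (not isolated)
13 | C2 ketone (1S,5R,6S) with C1–OSiMe3, C7–OBz and the 5,6-diacetal | O=C(OC[C@@]1(O[Si](C)(C)C)C(=O)CC[C@H]2O[C@](C)(OC)[C@@](C)(OC)O[C@H]12)c1ccccc1 | intermediate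
14 | C2 trimethylsilyl enol ether of 13 (C2=C3) | O=C(OC[C@@]1(O[Si](C)(C)C)C(O[Si](C)(C)C)=CC[C@H]2O[C@](C)(OC)[C@@](C)(OC)O[C@H]12)c1ccccc1 | intermediate
15 | C3=C4 enone with C1–OSiMe3 | O=C(OC[C@@]1(O[Si](C)(C)C)C(=O)C=C[C@H]2O[C@](C)(OC)[C@@](C)(OC)O[C@H]12)c1ccccc1 | intermediate (not isolated)
16 | C3=C4 enone with free C1–OH (1S,5R,6S) | O=C(OC[C@@]1(O)C(=O)C=C[C@H]2O[C@](C)(OC)[C@@](C)(OC)O[C@H]12)c1ccccc1 | intermediate
17 | (1R,2S,5R,6S) allylic alcohol, C2–OH trans to C1–OH, C7–OBz, 5,6-diacetal | O=C(OC[C@@]1(O)[C@@H](O)C=C[C@H]2O[C@](C)(OC)[C@@](C)(OC)O[C@H]12)c1ccccc1 | intermediate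
18 | C2-O-benzoate of 17 (C2,C7-dibenzoate diacetal) | O=C(OC[C@@]1(O)[C@@H](OC(=O)c3ccccc3)C=C[C@H]2O[C@](C)(OC)[C@@](C)(OC)O[C@H]12)c1ccccc1 | intermediate
19 | [(1S,2S,5R,6S)-2-(benzoyloxy)-1,5,6-trihydroxycyclohex-3-en-1-yl]methyl benzoate | O=C(OC[C@@]1(O)[C@@H](OC(=O)c2ccccc2)C=C[C@@H](O)[C@@H]1O)c1ccccc1 | target

## Step count and least certain steps

Total: 12 steps. Longest linear sequence: 12 steps (1 and 2 to 19); 4 and 9 are purchased.

**Step 2 (key step).** The most likely failure is slow or incomplete Henry closure at the near-neutral pH that the phosphate donor tolerates, or incomplete equilibration at C1, which would leave a mixture of C1 epimers. The fallback separates the two events. It sets out from 3 and 4, runs the aldolase reaction only to the open-chain stage 5, and hydrolyses the phosphate with acid phosphatase to (3S,4R)-1,3,4-trihydroxy-7-nitroheptan-2-one F1. The ring is then closed and equilibrated chemically with a catalytic tertiary amine in methanol, where the pH is no longer limited by the donor, and the route is rejoined at 7.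

**Step 7.** The likely problems are sluggish deprotonation, because the planar nitronate suffers allylic strain against the equatorial C7 arm, and elimination of trimethylsilanolate from the nitronate to a nitroalkene. The fallback avoids any nitronate. It sets out from 10 (step 6 is skipped) and applies a reductive Nef reaction with aqueous TiCl3 in dimethoxyethane at 25 °C, in which trivalent titanium reduces the neutral nitro group through the oxime and imine stage. This gives the α-hydroxy ketone [(1S,5R,6S) C2 ketone with free C1–OH, C7–OBz and the 5,6-diacetal] F2. Double silylation of F2 under the conditions of step 8 (2.5 equiv Me3SiOTf) rejoins the route at 14.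

**Step 10.** The likely problem is poor facial selectivity or no reaction if the hindered tertiary hydroxyl exchanges onto boron too slowly for intramolecular delivery. The fallback uses the intrinsic selectivity and then inverts. It sets out from 16 with a Luche reduction (NaBH4, CeCl3·7H2O, MeOH, −78 °C), where axial attack anti to the pseudoaxial C1–O bond should give the C2 epimer, the (1R,2R,5R,6S) allylic alcohol F3. A Mitsunobu reaction of F3 with benzoic acid (PPh3, diisopropyl azodicarboxylate, THF, 0 → 25 °C) inverts C2 and installs the benzoate in one operation, and the route is rejoined at 18 without step 11.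

**Step 4.** The likely problem is poor site selectivity of the acetalisation, with diol pairs that include the primary C7 hydroxyl competing with the C5/C6 pair. The fallback reverses the order of protection. It sets out from 7 and benzoylates the primary hydroxyl first (9, 2,4,6-collidine, CH2Cl2/DMF, −40 °C) to give [(1S,2R,5R,6S)-1,5,6-trihydroxy-2-nitrocyclohexyl]methyl benzoate F4. The diacetal is then formed under the conditions of step 4 on a substrate that has no primary hydroxyl left, and the route is rejoined at 10.

**Step 12.** The likely problems in strong aqueous acid are benzoyl migration to the freed hydroxyls and ionisation of the allylic C2–O bond. The fallback changes the diol protection before the allylic benzoate exists.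
- It sets out from 16 and removes the diacetal at the acid-stable enone stage (CF3CO2H/H2O) to give [(1S,5R,6S)-1,5,6-trihydroxy-2-oxocyclohex-3-en-1-yl]methyl benzoate F5.
- The two secondary hydroxyls are silylated (Et3SiCl, imidazole, DMF) to the 5,6-bis-O-triethylsilyl ether F6.
- The directed reduction of step 10 gives the (1R,2S,5R,6S) allylic alcohol F7.
- Benzoylation with 9 as in step 11 gives the C2,C7-dibenzoate F8.
- HF·pyridine in THF at 0 °C removes the silyl ethers under nearly neutral conditions, and the route is rejoined at 19.

## Further compounds

F1 | step 2 | (3S,4R)-1,3,4-trihydroxy-7-nitroheptan-2-one | O=C(CO)[C@@H](O)[C@H](O)CCC[N+](=O)[O-]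
F2 | step 7 | (1S,5R,6S) C2 ketone with free C1–OH, C7–OBz and the 5,6-diacetal | O=C(OC[C@@]1(O)C(=O)CC[C@H]2O[C@](C)(OC)[C@@](C)(OC)O[C@H]12)c1ccccc1
F3 | step 10 | (1R,2R,5R,6S) allylic alcohol, C2 epimer of 17 | O=C(OC[C@@]1(O)[C@H](O)C=C[C@H]2O[C@](C)(OC)[C@@](C)(OC)O[C@H]12)c1ccccc1
F4 | step 4 | [(1S,2R,5R,6S)-1,5,6-trihydroxy-2-nitrocyclohexyl]methyl benzoate | O=C(OC[C@@]1(O)[C@H]([N+](=O)[O-])CC[C@@H](O)[C@@H]1O)c1ccccc1
F5 | step 12 | [(1S,5R,6S)-1,5,6-trihydroxy-2-oxocyclohex-3-en-1-yl]methyl benzoate | O=C(OC[C@@]1(O)C(=O)C=C[C@@H](O)[C@@H]1O)c1ccccc1
F6 | step 12 | 5,6-bis-O-triethylsilyl ether of F5 | O=C(OC[C@@]1(O)C(=O)C=C[C@@H](O[Si](CC)(CC)CC)[C@@H]1O[Si](CC)(CC)CC)c1ccccc1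
F7 | step 12 | (1R,2S,5R,6S) allylic alcohol from F6, C2–OH trans to C1–OH | O=C(OC[C@@]1(O)[C@@H](O)C=C[C@@H](O[Si](CC)(CC)CC)[C@@H]1O[Si](CC)(CC)CC)c1ccccc1
F8 | step 12 | C2-O-benzoate of F7 | O=C(OC[C@@]1(O)[C@@H](OC(=O)c2ccccc2)C=C[C@@H](O[Si](CC)(CC)CC)[C@@H]1O[Si](CC)(CC)CC)c1ccccc1
A1 | alternative 1 | (Z)-enal oxime with the C1=C7 tert-butyldimethylsilyl enol ether and the C5/C6 acetonide | C=C(O[Si](C)(C)C(C)(C)C)[C@H]1OC(C)(C)O[C@@H]1/C=C\C=NO
A2 | alternative 1 | cyclohexene-fused isoxazoline with tert-butyldimethylsilyloxy at quaternary C1 | CC(C)(C)[Si](C)(C)O[C@]12CON=C1C=C[C@H]1OC(C)(C)O[C@@H]12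
A3 | alternative 2 | (1-hydroxycyclohexa-2,5-dien-1-yl)methyl benzoate | O=C(OCC1(O)C=CCC=C1)c1ccccc1
A4 | alternative 2 | syn epoxy alcohol with the C5/C6 oxirane cis to the C1 hydroxyl | O=C(OC[C@@]1(O)C=CC[C@H]2[C@@H]1O2)c1ccccc1
A5 | alternative 3 | 2,3-O-isopropylidene-4-O-tert-butyldimethylsilyl D-manno-1,5-lactone with an (E)-2-(4-methoxybenzyloxy)vinyl group at C5 | O=C1O[C@H](/C=C/OCc2ccc(OC)cc2)[C@@H](O[Si](C)(C)C(C)(C)C)[C@@H]2OC(C)(C)O[C@H]12
A6 | alternative 3 | cyclohexenecarboxylic acid with C7 as the acid, C2 as the 4-methoxybenzyl ether, C5 as the silyl ether and the C1/C6 acetonide | OC(=O)[C@@]1(OC2(C)C)[C@@H](OCc3ccc(OC)cc3)C=C[C@@H](O[Si](C)(C)C(C)(C)C)[C@@H]1O2
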